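The closed vessel held starting complex, incoming ligand and scavenger at constant temperature.

all flasks: starting complex 1.8 M

|  | incoming ligand | scavenger | remark | time |
|---|---|---|---|---|
| Tuesday's | 1.26 M | 0.45 M | run made earlier |  |
| Saturday's | 1.26 M | 1.8 M | run made earlier |  |
| Monday's | 1.9 M | 0.90 M | run made earlier |  |
| flask | 1.26 M | 0.900 M |  | 25 h |

| run | time / h | starting complex / % | complex with two exchanged / % |
|---|---|---|---|
| Tuesday's | 1.33 | 88.8 | 0.1 |
| Tuesday's | 2.50 | 82.3 | 1.5 |
| Tuesday's | 4.00 | 75.1 | 2.6 |
| Tuesday's | 8.00 | 66.0 | 5.1 |
| Tuesday's | 15.0 | 59.8 | 8.5 |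
| Saturday's | 1.33 | 89.1 | 0.2 |
| Saturday's | 2.50 | 81.9 | 0.9 |
| Saturday's | 4.00 | 75.1 | 2.2 |
| Saturday's | 8.00 | 65.8 | 4.6 |
| Saturday's | 15.0 | 58.6 | 6.4 |
| Monday's | 3.00 | 71.2 | 3.4 |
| Monday's | 6.00 | 58.4 | 7.5 |
| Monday's | 10.0 | 50.5 | 11.9 |
| Monday's | 12.0 | 47.5 | 13.4 |
| Monday's | 15.0 | 45.7 | 15.3 |

(each reading ± 0.3 percentage points)

* part of the starting complex that has reacted at 25 h
* share of the unused incoming ligand that is free and not bound as idle adduct, at 25 h

- the numbers in the tables scatter by 0.3 percentage points (one standard deviation)
- the earlier runs do not show how much of incoming ligand is bound; that part of a forecast is a guess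

I turned the second question round: what must be true for most unused ligand to be bound? I supposed that each exchange spends one incoming ligand and frees one leaving ligand, which the scavenger removes and the idle adduct needs. Counting the loss of starting complex plus one more release for each complex with two exchanged, I put Tuesday's release at its last reading at 0.877 M against 0.45 M of scavenger, so if the scavenger had taken its full charge, my estimate of the uncovered part was 0.427 M. Between its last two readings that run lost starting complex at 86.1% of Saturday's pace, a ratio read from numbers that scatter by 0.3 percentage points. I assumed that this small shortfall was the bound correction, which gave the hold, a rough reading of bound per free ligand for each molar of uncovered leaving ligand: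

hold = (1/keep − 1)/uncovered = 0.378 M⁻¹

By this reading, equal bound and free ligand need c(leaving ligand) = 2.65 M, more than the flask's 1.26 M of incoming ligand, which pays for the releases. With the scavenger keeping pace, I estimated at most 0.360 M of leaving ligand uncovered in the flask, and the hold then gave a free share of at least 88.0%.

The forecast said 44.5% and 18%, holding that “ligand seems to drift slowly into an idle form”.

The flask gave 43.7% and 96.9%.

    starting complex + incoming ligand ⇌ leaving ligand + complex with one exchanged (K = 3.40, k = 2.20 × 10⁻⁵ M⁻¹ s⁻¹)
    complex with one exchanged + incoming ligand ⇌ leaving ligand + complex with two exchanged (K = 1.80, k = 2.00 × 10⁻⁵ M⁻¹ s⁻¹)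
    complex with two exchanged + incoming ligand ⇌ leaving ligand + complex with three exchanged (K = 0.170, k = 6.10 × 10⁻⁵ M⁻¹ s⁻¹)
    leaving ligand + incoming ligand ⇌ idle adduct, settled at all times (K = 0.220 M⁻¹)
    scavenger + leaving ligand → scavenged by-product (k = 1.80 × 10⁻⁴ M⁻¹ s⁻¹)
    incoming ligand → decomposed reagent (k = 7.60 × 10⁻⁶ s⁻¹)

The midpoint of the scavenger's take of leaving ligand up to 25 h came at 6.00 h, and the flask ended with c(leaving ligand) at 0.145 M against 0.845 M of scavenged by-product. With the hold, that leaving ligand gives a free share of 94.8%.

In the neighbour flask with 0.36 M of scavenger, the same reckoning allows at most 0.900 M uncovered, and the hold gives an estimated free share of at least 74.6%. That neighbour computed to 89.1%, with 0.554 M of leaving ligand standing.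

The earlier runs and the new flask come from a simulation with made-up constants; the scatter is artificial.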